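**Retrosynthetic overview**

1. The target is a (3S,4S)-dibenzylbutyrolactone (ring A). Its aryl rings B (on the β-benzyl) and C (on the α-benzyl) each carry, ortho to the phenol, a 1-guaiacylpropane-1,3-diol arm (outer rings D and E; arm atoms C7–C9 on ring B, C7′–C9′ on ring C).
2. Feature used: C7 is a benzylic carbinol para to the O4 oxygen of outer ring D and 1,3 to the C9 oxygen (likewise C7′/ring E/C9′). The C7–O bond is therefore made from a C7 methylene by DDQ hydride abstraction, with the C9 tert-butyl carbonate delivering oxygen and closing a 4,5-trans 1,3-dioxan-2-one.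
3. C8 is set by Evans alkylation of the ring B arylacetyl oxazolidinone with 4-benzyloxy-3-methoxybenzyl bromide. The antipodal auxiliary gives the ring C arm, whose C7′ is then inverted (Mitsunobu).
4. Ring A: the ring B arm, as aryl Grignard reagent, opens a (1R,5S)-cyclopropane-fused lactone to the (S)-β-benzyl lactone. The ring C arm, as benzylic bromide, alkylates its enolate trans. Fluoride and then hydrogenolysis unmask the target.
5. Ring order: dioxanone of the ring B arm, dioxanone of the ring C arm (both temporary), then the cyclopropane-fused lactone that brings ring A; all aromatic rings are bought.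

Key step: step 11

Remarks. Abbreviations: TIPS = triisopropylsilyl, TBS = tert-butyldimethylsilyl, Boc = tert-butoxycarbonyl, Bn = benzyl. The key reaction is repeated on the antipodal substrate in step 18. Acid chloride 8 is made once, on a scale that supplies both auxiliary loadings (steps 7 and 14). Assumption: the ring B and ring C phenols are carried through the key step as tert-butyl carbonates, because one Boc2O treatment then makes both the nucleophilic C9 carbonate and the deactivating aryl ester, and one methanolysis removes both.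

**Route**

Step 1
Reactants: 1 5-bromo-2-hydroxy-3-methoxybenzaldehyde
Product: 2 5-bromo-3-methoxy-2-(triisopropylsilyloxy)benzaldehyde
Conditions: i-Pr3SiCl, imidazole, DMAP (cat.), DMF, rt
Reagents that add atoms: triisopropylsilyl chloride CC(C)[Si](Cl)(C(C)C)C(C)C
Why: Silyl ether formation masks the phenol with a group that tolerates ylide, enolate and borohydride chemistry and is removed later by fluoride.

Step 2
Reactants: 2 5-bromo-3-methoxy-2-(triisopropylsilyloxy)benzaldehyde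
Product: 3 [4-bromo-2-methoxy-6-(2-methoxyethenyl)phenoxy]triisopropylsilane (E/Z mixture)
Conditions: MeOCH2PPh3Cl, KOtBu, THF, 0 °C; then 2, 0 °C → rt
Reagents that add atoms: (methoxymethyl)triphenylphosphonium chloride [Cl-].COC[P+](c1ccccc1)(c1ccccc1)c1ccccc1
Why: Wittig methoxymethylenation adds the carbon that becomes C9 (the aldehyde carbon becomes C8); alkene geometry is irrelevant.

Step 3
Reactants: 3 enol ether
Product: 4 2-[5-bromo-3-methoxy-2-(triisopropylsilyloxy)phenyl]acetaldehyde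
Conditions: 2 M HCl, THF, rt
Reagents that add atoms: water O
Why: Acid hydrolysis of the enol ether should give the arylacetaldehyde, the aryl TIPS ether being stable to dilute acid at room temperature.

Step 4
Reactants: 4 arylacetaldehyde
Product: 5 2-[5-bromo-3-methoxy-2-(triisopropylsilyloxy)phenyl]acetic acid
Conditions: NaClO2, NaH2PO4, 2-methyl-2-butene, t-BuOH/H2O, 0 °C → rt
Reagents that add atoms: sodium chlorite [Na+].[O-]Cl=O
Why: Pinnick oxidation converts the aldehyde to the acid without touching the electron-rich ring, since the hypochlorite formed is scavenged by the alkene.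

Step 5
Reactants: 6 4-benzyloxy-3-methoxybenzyl alcohol
Product: 7 4-benzyloxy-3-methoxybenzyl bromide
Conditions: PBr3, Et2O, 0 °C
Reagents that add atoms: phosphorus tribromide BrP(Br)Br
Why: Bromide formation from a benzylic alcohol by substitution of its bromophosphite; the bromide is used fresh.

Step 6
Reactants: 5 arylacetic acid
Product: 8 2-[5-bromo-3-methoxy-2-(triisopropylsilyloxy)phenyl]acetyl chloride
Conditions: (COCl)2, DMF (cat.), CH2Cl2, 0 °C → rt; evaporate, use crude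
Reagents that add atoms: oxalyl chloride ClC(=O)C(=O)Cl
Why: Acid chloride formation with oxalyl chloride under chloroiminium (Vilsmeier-type) catalysis gives, after evaporation of the volatile by-products, one acyl donor for both auxiliaries; the hindered aryl TIPS ether should survive the brief exposure to HCl.

Step 7
Reactants: 8 arylacetyl chloride; 9 (S)-4-benzyl-2-oxazolidinone
Product: 10 (4S)-4-benzyl-3-{[5-bromo-3-methoxy-2-(triisopropylsilyloxy)phenyl]acetyl}oxazolidin-2-one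
Conditions: Et3N, DMAP (cat.), CH2Cl2, 0 °C → rt, slow addition of 8
Reagents that add atoms: none
Why: N-acylation of the oxazolidinone by the acid chloride under Et3N with DMAP as acyl-transfer catalyst loads the Evans auxiliary without a strong base near the aryl bromide, and slow addition keeps ketene formation from the arylacetyl chloride low.

Step 8
Reactants: 10 (S)-imide; 7 4-benzyloxy-3-methoxybenzyl bromide
Product: 12 (4S)-4-benzyl-3-[(2S)-3-(4-benzyloxy-3-methoxyphenyl)-2-(5-bromo-3-methoxy-2-triisopropylsilyloxyphenyl)propanoyl]oxazolidin-2-one, via sodium Z-enolate 11 (not isolated)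
Conditions: NaN(SiMe3)2, THF, −78 °C; then 7, −78 → −40 °C
Reagents that add atoms: none
Why: Evans asymmetric alkylation: the chelated sodium Z-enolate is benzylated on the face away from the C4 benzyl group of the auxiliary, which should set C8 as S (the minor diastereomer is removed by chromatography).

Step 9
Reactants: 12 alkylated (S)-imide
Product: 13 (2S)-3-(4-benzyloxy-3-methoxyphenyl)-2-[5-bromo-3-methoxy-2-(triisopropylsilyloxy)phenyl]propan-1-ol
Conditions: LiBH4, H2O (1 equiv), Et2O, 0 °C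
Reagents that add atoms: none
Why: Reductive cleavage of the N-acyl oxazolidinone to the primary alcohol avoids basic conditions that could epimerise the α-aryl centre, and the auxiliary is recovered.

Step 10
Reactants: 13 (2S)-alcohol
Product: 15 tert-butyl (2S)-3-(4-benzyloxy-3-methoxyphenyl)-2-[5-bromo-2-(tert-butoxycarbonyloxy)-3-methoxyphenyl]propyl carbonate, via free phenol alcohol 14 (not isolated)
Conditions: Bu4NF, THF, 0 °C; then Boc2O (3 equiv), DMAP (cat.), rt
Reagents that add atoms: di-tert-butyl dicarbonate CC(C)(C)OC(=O)OC(=O)OC(C)(C)C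
Why: Fluoride desilylation gives the phenoxide, which like the primary alcohol is converted to its tert-butyl carbonate by Boc2O under DMAP catalysis (O-acylation).

Step 11
Reactants: 15 (2S)-bis(tert-butyl carbonate)
Product: 18 tert-butyl 2-[(4S,5S)-4-(4-benzyloxy-3-methoxyphenyl)-2-oxo-1,3-dioxan-5-yl]-4-bromo-6-methoxyphenyl carbonate (4,5-trans), via benzylic cation 16 (not isolated), via dioxan-2-ylium ion 17 (not isolated)
Conditions: DDQ (1.5 equiv), 2,6-dichloropyridine, 4 Å MS, ClCH2CH2Cl, 0 °C → rt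
Reagents that add atoms: none
Why: Proposed new method: DDQ forms a charge-transfer complex with the 3-methoxy-4-benzyloxyphenyl ring D and abstracts hydride from C7 to give the para-benzyloxybenzyl cation 16; the carbonyl oxygen of the C9 tert-butyl carbonate adds to it to give the 2-tert-butoxy-1,3-dioxan-2-ylium ion 17, which loses its tert-butyl group as 2-methylpropene. The closest known reaction types are DDQ oxidation of para-alkoxybenzylic C–H bonds with capture by a tethered oxygen nucleophile, and cyclisation of homoallylic tert-butyl carbonates onto iodonium ions (iodocarbonate formation). The one ring closed is the 1,3-dioxan-2-one, by 6-exo attack of oxygen on the trigonal C7 through a chair. In that chair ring B on C8 and ring D on C7 both sit equatorial, so the existing C8 centre should set C7 as S (4,5-trans). The step needs site selectivity for C7–H over C8–H, the OCH2Ph groups and the ring B positions: ring D is the only electron-rich arene because ring B carries an O-Boc group and bromine, and aryl benzyl ether CH2 groups are inert to DDQ under these conditions. The main competitor is loss of H8 from 16 to a stilbene, which the weak base 2,6-dichloropyridine and the close carbonate are meant to hold back, while the product carbonate deactivates C7 toward a second oxidation.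

Step 12
Reactants: 18 (4S,5S)-cyclic carbonate
Product: 20 (1S,2S)-1-(4-benzyloxy-3-methoxyphenyl)-2-(2-benzyloxy-5-bromo-3-methoxyphenyl)propane-1,3-diol, via phenol triol 19 (not isolated)
Conditions: K2CO3, MeOH, rt; evaporate; then BnBr, DMF, rt → 40 °C
Reagents that add atoms: benzyl bromide BrCc1ccccc1
Why: Carbonate methanolysis (transesterification) frees the 1,3-diol and the ring B phenol, and only the phenoxide is then O-benzylated under K2CO3 (Williamson ether synthesis).

Step 13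
Reactants: 20 (1S,2S)-diol
Product: 21 (1S,2S)-1-(4-benzyloxy-3-methoxyphenyl)-2-(2-benzyloxy-5-bromo-3-methoxyphenyl)-1,3-bis(tert-butyldimethylsilyloxy)propane
Conditions: t-BuMe2SiOTf, 2,6-lutidine, CH2Cl2, −78 → 0 °C
Reagents that add atoms: tert-butyldimethylsilyl triflate CC(C)(C)[Si](C)(C)OS(=O)(=O)C(F)(F)F
Why: Silyl triflate silylation of both hydroxyls gives a diol protection that tolerates aryllithium and enolate chemistry and is later removed by fluoride without acid.

Step 14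
Reactants: 8 arylacetyl chloride; 22 (R)-4-benzyl-2-oxazolidinone
Product: 23 (4R)-4-benzyl-3-{[5-bromo-3-methoxy-2-(triisopropylsilyloxy)phenyl]acetyl}oxazolidin-2-one
Conditions: Et3N, DMAP (cat.), CH2Cl2, 0 °C → rt, slow addition of 8
Reagents that add atoms: none
Why: N-acylation of the oxazolidinone by the acid chloride under Et3N/DMAP catalysis as in step 7, now with the antipodal auxiliary for the ring C arm.

Step 15
Reactants: 23 (R)-imide; 7 4-benzyloxy-3-methoxybenzyl bromide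
Product: 25 (4R)-4-benzyl-3-[(2R)-3-(4-benzyloxy-3-methoxyphenyl)-2-(5-bromo-3-methoxy-2-triisopropylsilyloxyphenyl)propanoyl]oxazolidin-2-one, via sodium Z-enolate 24 (not isolated)
Conditions: NaN(SiMe3)2, THF, −78 °C; then 7, −78 → −40 °C
Reagents that add atoms: none
Why: Evans asymmetric alkylation as in step 8; the R auxiliary shields the opposite enolate face and should set C8′ as R.

Step 16
Reactants: 25 alkylated (R)-imide
Product: 26 (2R)-3-(4-benzyloxy-3-methoxyphenyl)-2-[5-bromo-3-methoxy-2-(triisopropylsilyloxy)phenyl]propan-1-ol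
Conditions: LiBH4, H2O (1 equiv), Et2O, 0 °C
Reagents that add atoms: none
Why: Reductive cleavage of the auxiliary as in step 9.

Step 17
Reactants: 26 (2R)-alcohol
Product: 28 tert-butyl (2R)-3-(4-benzyloxy-3-methoxyphenyl)-2-[5-bromo-2-(tert-butoxycarbonyloxy)-3-methoxyphenyl]propyl carbonate, via free phenol alcohol 27 (not isolated)
Conditions: Bu4NF, THF, 0 °C; then Boc2O (3 equiv), DMAP (cat.), rt
Reagents that add atoms: di-tert-butyl dicarbonate CC(C)(C)OC(=O)OC(=O)OC(C)(C)C
Why: Desilylation and double O-acylation with Boc2O as in step 10.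

Step 18
Reactants: 28 (2R)-bis(tert-butyl carbonate)
Product: 31 tert-butyl 2-[(4R,5R)-4-(4-benzyloxy-3-methoxyphenyl)-2-oxo-1,3-dioxan-5-yl]-4-bromo-6-methoxyphenyl carbonate (4,5-trans), via benzylic cation 29 (not isolated), via dioxan-2-ylium ion 30 (not isolated)
Conditions: DDQ (1.5 equiv), 2,6-dichloropyridine, 4 Å MS, ClCH2CH2Cl, 0 °C → rt
Reagents that add atoms: none
Why: Proposed new method: the same DDQ hydride abstraction at C7′ (para to the ring E oxygen), 6-exo capture of cation 29 by the C9′ tert-butyl carbonate oxygen and loss of 2-methylpropene from 30 as in step 11, run on the enantiomer, so the chair with both aryl groups equatorial should give the 4R,5R trans carbonate; the closest known types are DDQ benzylic C–H oxidation with a tethered oxygen nucleophile and iodocarbonate cyclisation.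

Step 19
Reactants: 31 (4R,5R)-cyclic carbonate
Product: 33 (1R,2R)-1-(4-benzyloxy-3-methoxyphenyl)-2-(2-benzyloxy-5-bromo-3-methoxyphenyl)propane-1,3-diol, via phenol triol 32 (not isolated)
Conditions: K2CO3, MeOH, rt; evaporate; then BnBr, DMF, rt → 40 °C
Reagents that add atoms: benzyl bromide BrCc1ccccc1
Why: Carbonate methanolysis and selective phenol benzylation as in step 12.

Step 20
Reactants: 33 (1R,2R)-diol
Product: 34 (1R,2R)-1-(4-benzyloxy-3-methoxyphenyl)-2-(2-benzyloxy-5-bromo-3-methoxyphenyl)-3-(tert-butyldimethylsilyloxy)propan-1-ol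
Conditions: t-BuMe2SiCl, imidazole, CH2Cl2, 0 °C
Reagents that add atoms: tert-butyldimethylsilyl chloride CC(C)(C)[Si](C)(C)Cl
Why: Silyl chloride with imidazole silylates the primary C9′ hydroxyl selectively over the hindered secondary benzylic one.

Step 21
Reactants: 34 (1R,2R)-mono-TBS alcohol
Product: 35 (1S,2R)-1-(4-benzyloxy-3-methoxyphenyl)-2-(2-benzyloxy-5-bromo-3-methoxyphenyl)-3-(tert-butyldimethylsilyloxy)propyl 4-nitrobenzoate
Conditions: 4-nitrobenzoic acid, PPh3, DIAD, toluene, −20 → 0 °C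
Reagents that add atoms: 4-nitrobenzoic acid OC(=O)c1ccc(cc1)[N+](=O)[O-]
Why: Mitsunobu esterification displaces the oxyphosphonium group by carboxylate with inversion, which should turn C7′ from R to S; the non-polar solvent and low temperature are chosen to disfavour ionisation.

Step 22
Reactants: 35 (1S,2R)-4-nitrobenzoate
Product: 36 (1S,2R)-1-(4-benzyloxy-3-methoxyphenyl)-2-(2-benzyloxy-5-bromo-3-methoxyphenyl)-3-(tert-butyldimethylsilyloxy)propan-1-ol
Conditions: K2CO3, MeOH, rt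
Reagents that add atoms: none
Why: Ester methanolysis breaks the acyl–oxygen bond, so the new C7′ configuration is kept; any 1,3-silyl shift is harmless because step 23 silylates both oxygens.

Step 23
Reactants: 36 (1S,2R)-alcohol
Product: 37 (1S,2R)-1-(4-benzyloxy-3-methoxyphenyl)-2-(2-benzyloxy-5-bromo-3-methoxyphenyl)-1,3-bis(tert-butyldimethylsilyloxy)propane
Conditions: t-BuMe2SiOTf, 2,6-lutidine, CH2Cl2, −78 → 0 °C
Reagents that add atoms: tert-butyldimethylsilyl triflate CC(C)(C)[Si](C)(C)OS(=O)(=O)C(F)(F)F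
Why: Silyl triflate silylation of the hindered secondary alcohol completes the bis-silyl protection of the ring C arm.

Step 24
Reactants: 37 ring C arm aryl bromide
Product: 40 {4-benzyloxy-3-[(1S,2R)-1-(4-benzyloxy-3-methoxyphenyl)-1,3-bis(tert-butyldimethylsilyloxy)propan-2-yl]-5-methoxyphenyl}methanol, via aryllithium 38 (not isolated), via aldehyde 39 (not isolated)
Conditions: t-BuLi (2.1 equiv), THF, −78 °C; DMF, −78 → 0 °C; then MeOH, NaBH4, 0 °C
Reagents that add atoms: N,N-dimethylformamide CN(C)C=O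
Why: Bromine–lithium exchange, formylation of the aryllithium with DMF and borohydride reduction in the same flask turn the aryl bromide into the benzylic alcohol.

Step 25
Reactants: 40 benzylic alcohol
Product: 41 ring C arm benzylic bromide (CH2Br in place of CH2OH of 40)
Conditions: CBr4, PPh3, CH2Cl2, 0 °C
Reagents that add atoms: carbon tetrabromide BrC(Br)(Br)Br
Why: Appel bromination works under neutral conditions that spare the silyl ethers; the electron-rich benzylic bromide is used at once.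

Step 26
Reactants: 42 (S)-epichlorohydrin; 43 diethyl malonate
Product: 44 ethyl (1R,5S)-2-oxo-3-oxabicyclo[3.1.0]hexane-1-carboxylate
Conditions: NaOEt, EtOH, reflux
Reagents that add atoms: none
Why: Known malonate cyclopropanation–lactonisation of epichlorohydrin (epoxide opening at CH2, epoxide re-formation with loss of chloride, cyclopropane closure with inversion at CH, lactonisation), which carries the S centre of 42 into C5 of the 1R,5S lactone.

Step 27
Reactants: 21 ring B arm aryl bromide; 44 cyclopropane-fused lactone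
Product: 47 ethyl (3R,4S)-4-(arylmethyl)-2-oxotetrahydrofuran-3-carboxylate (aryl = ring B arm; trans shown; C3 epimerisable), via aryllithium 45 (not isolated), via arylmagnesium bromide 46 (not isolated)
Conditions: t-BuLi (2.05 equiv), THF, −78 °C; MgBr2·OEt2, −78 → −20 °C; CuI (0.15 equiv), then 44 (0.8 equiv), −30 → 0 °C
Reagents that add atoms: none
Why: Copper-catalysed homoconjugate addition of the aryl Grignard reagent to the doubly activated cyclopropane at its CH2 carbon should give the β-arylmethyl lactone with the former C5 (now the S β-carbon of ring A) untouched.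

Step 28
Reactants: 47 α-ethoxycarbonyl lactone
Product: 49 (4S)-4-(arylmethyl)dihydrofuran-2(3H)-one (aryl = ring B arm), via lactone acid 48 (not isolated)
Conditions: LiOH, THF/H2O, 0 °C → rt; 1 M HCl to pH 3, 0 °C; then toluene, 100 °C
Reagents that add atoms: none
Why: Saponification, relactonisation on acidification and thermal decarboxylation of the malonic-type acid remove the activating ester without the hot chloride of a Krapcho reaction, which could cleave the silyl ethers.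

Step 29
Reactants: 49 (S)-β-benzyl lactone; 41 ring C arm benzylic bromide
Product: 51 tetra-O-benzyl tetra-O-TBS derivative of the target with (3S,4S)-trans lactone, via lithium enolate 50 (not isolated)
Conditions: LiN(SiMe3)2, THF, −78 °C; then 41, DMPU, −78 → −20 °C
Reagents that add atoms: none
Why: Alkylation of the lactone lithium enolate on the face anti to the β-substituent (1,2-induction, the standard entry to trans-dibenzylbutyrolactones) should set the α-carbon as S.

Step 30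
Reactants: 51 fully protected lactone
Product: 52 tetra-O-benzyl ether of the target
Conditions: Bu4NF, AcOH, THF, rt → 40 °C
Reagents that add atoms: none
Why: Fluoride desilylation buffered with acetic acid should remove the four silyl ethers without acid-promoted ionisation at C7 or C7′ and without opening the lactone.

Step 31
Reactants: 52 tetra-O-benzyl ether
Product: 53 CNP0113972.1
Conditions: H2 (1 atm), Pd/C (10 wt%), EtOAc/EtOH, rt
Reagents that add atoms: none
Why: Hydrogenolysis of the four aryl benzyl ethers over palladium under neutral conditions, where benzylic alcohols are cleaved much more slowly than benzyl ethers, should release the target; the reaction is stopped once the ethers are consumed.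

**Compound list**

1 | 5-bromo-2-hydroxy-3-methoxybenzaldehyde | COc1cc(Br)cc(C=O)c1O | starting material
2 | 5-bromo-3-methoxy-2-(triisopropylsilyloxy)benzaldehyde | COc1cc(Br)cc(C=O)c1O[Si](C(C)C)(C(C)C)C(C)C | intermediate
3 | [4-bromo-2-methoxy-6-(2-methoxyethenyl)phenoxy]triisopropylsilane, E/Z mixture | COC=Cc1cc(Br)cc(OC)c1O[Si](C(C)C)(C(C)C)C(C)C | intermediate
4 | 2-[5-bromo-3-methoxy-2-(triisopropylsilyloxy)phenyl]acetaldehyde | O=CCc1cc(Br)cc(OC)c1O[Si](C(C)C)(C(C)C)C(C)C | intermediate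
5 | 2-[5-bromo-3-methoxy-2-(triisopropylsilyloxy)phenyl]acetic acid | OC(=O)Cc1cc(Br)cc(OC)c1O[Si](C(C)C)(C(C)C)C(C)C | intermediate
6 | 4-benzyloxy-3-methoxybenzyl alcohol | COc1cc(CO)ccc1OCc1ccccc1 | starting material
7 | 4-benzyloxy-3-methoxybenzyl bromide | COc1cc(CBr)ccc1OCc1ccccc1 | intermediate
8 | 2-[5-bromo-3-methoxy-2-(triisopropylsilyloxy)phenyl]acetyl chloride | ClC(=O)Cc1cc(Br)cc(OC)c1O[Si](C(C)C)(C(C)C)C(C)C | intermediate
9 | (S)-4-benzyl-2-oxazolidinone | O=C1N[C@@H](Cc2ccccc2)CO1 | starting material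
10 | (4S)-4-benzyl-3-{[5-bromo-3-methoxy-2-(triisopropylsilyloxy)phenyl]acetyl}oxazolidin-2-one | O=C(Cc1cc(Br)cc(OC)c1O[Si](C(C)C)(C(C)C)C(C)C)N1[C@@H](Cc2ccccc2)COC1=O | intermediate
11 | sodium Z-enolate of 10 | [Na+].[O-]/C(=C\c1cc(Br)cc(OC)c1O[Si](C(C)C)(C(C)C)C(C)C)N1[C@@H](Cc2ccccc2)COC1=O | intermediate
12 | (4S)-4-benzyl-3-[(2S)-3-(4-benzyloxy-3-methoxyphenyl)-2-(5-bromo-3-methoxy-2-triisopropylsilyloxyphenyl)propanoyl]oxazolidin-2-one | COc1cc(ccc1OCc1ccccc1)C[C@H](C(=O)N1[C@@H](Cc2ccccc2)COC1=O)c1cc(Br)cc(OC)c1O[Si](C(C)C)(C(C)C)C(C)C | intermediate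
13 | (2S)-3-(4-benzyloxy-3-methoxyphenyl)-2-[5-bromo-3-methoxy-2-(triisopropylsilyloxy)phenyl]propan-1-ol | COc1cc(ccc1OCc1ccccc1)C[C@H](CO)c1cc(Br)cc(OC)c1O[Si](C(C)C)(C(C)C)C(C)C | intermediate
14 | 2-[(2S)-1-(4-benzyloxy-3-methoxyphenyl)-3-hydroxypropan-2-yl]-4-bromo-6-methoxyphenol | COc1cc(ccc1OCc1ccccc1)C[C@H](CO)c1cc(Br)cc(OC)c1O | intermediate
15 | tert-butyl (2S)-3-(4-benzyloxy-3-methoxyphenyl)-2-[5-bromo-2-(tert-butoxycarbonyloxy)-3-methoxyphenyl]propyl carbonate (key-step precursor) | COc1cc(ccc1OCc1ccccc1)C[C@H](COC(=O)OC(C)(C)C)c1cc(Br)cc(OC)c1OC(=O)OC(C)(C)C | intermediate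
16 | C7 benzylic cation from 15 (8S) | COc1cc(ccc1OCc1ccccc1)[CH+][C@H](COC(=O)OC(C)(C)C)c1cc(Br)cc(OC)c1OC(=O)OC(C)(C)C | intermediate
17 | (4S,5S)-2-tert-butoxy-4,5-diaryl-1,3-dioxan-2-ylium ion | COc1cc(ccc1OCc1ccccc1)[C@@H](OC(OC(C)(C)C)=[O+]2)[C@H](C2)c2cc(Br)cc(OC)c2OC(=O)OC(C)(C)C | intermediate
18 | tert-butyl 2-[(4S,5S)-4-(4-benzyloxy-3-methoxyphenyl)-2-oxo-1,3-dioxan-5-yl]-4-bromo-6-methoxyphenyl carbonate (key-step product) | COc1cc(ccc1OCc1ccccc1)[C@@H](OC(=O)O2)[C@H](C2)c2cc(Br)cc(OC)c2OC(=O)OC(C)(C)C | intermediate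
19 | (1S,2S)-1-(4-benzyloxy-3-methoxyphenyl)-2-(5-bromo-2-hydroxy-3-methoxyphenyl)propane-1,3-diol | COc1cc(ccc1OCc1ccccc1)[C@@H](O)[C@H](CO)c1cc(Br)cc(OC)c1O | intermediate
20 | (1S,2S)-1-(4-benzyloxy-3-methoxyphenyl)-2-(2-benzyloxy-5-bromo-3-methoxyphenyl)propane-1,3-diol | COc1cc(ccc1OCc1ccccc1)[C@@H](O)[C@H](CO)c1cc(Br)cc(OC)c1OCc1ccccc1 | intermediate
21 | (1S,2S)-1-(4-benzyloxy-3-methoxyphenyl)-2-(2-benzyloxy-5-bromo-3-methoxyphenyl)-1,3-bis(tert-butyldimethylsilyloxy)propane | COc1cc(ccc1OCc1ccccc1)[C@@H](O[Si](C)(C)C(C)(C)C)[C@H](CO[Si](C)(C)C(C)(C)C)c1cc(Br)cc(OC)c1OCc1ccccc1 | intermediate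
22 | (R)-4-benzyl-2-oxazolidinone | O=C1N[C@H](Cc2ccccc2)CO1 | starting material
23 | (4R)-4-benzyl-3-{[5-bromo-3-methoxy-2-(triisopropylsilyloxy)phenyl]acetyl}oxazolidin-2-one | O=C(Cc1cc(Br)cc(OC)c1O[Si](C(C)C)(C(C)C)C(C)C)N1[C@H](Cc2ccccc2)COC1=O | intermediate
24 | sodium Z-enolate of 23 | [Na+].[O-]/C(=C\c1cc(Br)cc(OC)c1O[Si](C(C)C)(C(C)C)C(C)C)N1[C@H](Cc2ccccc2)COC1=O | intermediate
25 | (4R)-4-benzyl-3-[(2R)-3-(4-benzyloxy-3-methoxyphenyl)-2-(5-bromo-3-methoxy-2-triisopropylsilyloxyphenyl)propanoyl]oxazolidin-2-one | COc1cc(ccc1OCc1ccccc1)C[C@@H](C(=O)N1[C@H](Cc2ccccc2)COC1=O)c1cc(Br)cc(OC)c1O[Si](C(C)C)(C(C)C)C(C)C | intermediate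
26 | (2R)-3-(4-benzyloxy-3-methoxyphenyl)-2-[5-bromo-3-methoxy-2-(triisopropylsilyloxy)phenyl]propan-1-ol | COc1cc(ccc1OCc1ccccc1)C[C@@H](CO)c1cc(Br)cc(OC)c1O[Si](C(C)C)(C(C)C)C(C)C | intermediate
27 | 2-[(2R)-1-(4-benzyloxy-3-methoxyphenyl)-3-hydroxypropan-2-yl]-4-bromo-6-methoxyphenol | COc1cc(ccc1OCc1ccccc1)C[C@@H](CO)c1cc(Br)cc(OC)c1O | intermediate
28 | tert-butyl (2R)-3-(4-benzyloxy-3-methoxyphenyl)-2-[5-bromo-2-(tert-butoxycarbonyloxy)-3-methoxyphenyl]propyl carbonate | COc1cc(ccc1OCc1ccccc1)C[C@@H](COC(=O)OC(C)(C)C)c1cc(Br)cc(OC)c1OC(=O)OC(C)(C)C | intermediate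
29 | C7′ benzylic cation from 28 (8′R) | COc1cc(ccc1OCc1ccccc1)[CH+][C@@H](COC(=O)OC(C)(C)C)c1cc(Br)cc(OC)c1OC(=O)OC(C)(C)C | intermediate
30 | (4R,5R)-2-tert-butoxy-4,5-diaryl-1,3-dioxan-2-ylium ion | COc1cc(ccc1OCc1ccccc1)[C@H](OC(OC(C)(C)C)=[O+]2)[C@@H](C2)c2cc(Br)cc(OC)c2OC(=O)OC(C)(C)C | intermediate
31 | tert-butyl 2-[(4R,5R)-4-(4-benzyloxy-3-methoxyphenyl)-2-oxo-1,3-dioxan-5-yl]-4-bromo-6-methoxyphenyl carbonate | COc1cc(ccc1OCc1ccccc1)[C@H](OC(=O)O2)[C@@H](C2)c2cc(Br)cc(OC)c2OC(=O)OC(C)(C)C | intermediate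
32 | (1R,2R)-1-(4-benzyloxy-3-methoxyphenyl)-2-(5-bromo-2-hydroxy-3-methoxyphenyl)propane-1,3-diol | COc1cc(ccc1OCc1ccccc1)[C@H](O)[C@@H](CO)c1cc(Br)cc(OC)c1O | intermediate
33 | (1R,2R)-1-(4-benzyloxy-3-methoxyphenyl)-2-(2-benzyloxy-5-bromo-3-methoxyphenyl)propane-1,3-diol | COc1cc(ccc1OCc1ccccc1)[C@H](O)[C@@H](CO)c1cc(Br)cc(OC)c1OCc1ccccc1 | intermediate
34 | (1R,2R)-1-(4-benzyloxy-3-methoxyphenyl)-2-(2-benzyloxy-5-bromo-3-methoxyphenyl)-3-(tert-butyldimethylsilyloxy)propan-1-ol | COc1cc(ccc1OCc1ccccc1)[C@H](O)[C@@H](CO[Si](C)(C)C(C)(C)C)c1cc(Br)cc(OC)c1OCc1ccccc1 | intermediate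
35 | (1S,2R)-1-(4-benzyloxy-3-methoxyphenyl)-2-(2-benzyloxy-5-bromo-3-methoxyphenyl)-3-(tert-butyldimethylsilyloxy)propyl 4-nitrobenzoate | COc1cc(ccc1OCc1ccccc1)[C@@H](OC(=O)c1ccc(cc1)[N+](=O)[O-])[C@@H](CO[Si](C)(C)C(C)(C)C)c1cc(Br)cc(OC)c1OCc1ccccc1 | intermediate
36 | (1S,2R)-1-(4-benzyloxy-3-methoxyphenyl)-2-(2-benzyloxy-5-bromo-3-methoxyphenyl)-3-(tert-butyldimethylsilyloxy)propan-1-ol | COc1cc(ccc1OCc1ccccc1)[C@@H](O)[C@@H](CO[Si](C)(C)C(C)(C)C)c1cc(Br)cc(OC)c1OCc1ccccc1 | intermediate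
37 | (1S,2R)-1-(4-benzyloxy-3-methoxyphenyl)-2-(2-benzyloxy-5-bromo-3-methoxyphenyl)-1,3-bis(tert-butyldimethylsilyloxy)propane | COc1cc(ccc1OCc1ccccc1)[C@@H](O[Si](C)(C)C(C)(C)C)[C@@H](CO[Si](C)(C)C(C)(C)C)c1cc(Br)cc(OC)c1OCc1ccccc1 | intermediate
38 | aryllithium from 37 (Li in place of Br) | COc1cc(ccc1OCc1ccccc1)[C@@H](O[Si](C)(C)C(C)(C)C)[C@@H](CO[Si](C)(C)C(C)(C)C)c1cc([Li])cc(OC)c1OCc1ccccc1 | intermediate
39 | 4-benzyloxy-3-[(1S,2R)-1-(4-benzyloxy-3-methoxyphenyl)-1,3-bis(tert-butyldimethylsilyloxy)propan-2-yl]-5-methoxybenzaldehyde | COc1cc(ccc1OCc1ccccc1)[C@@H](O[Si](C)(C)C(C)(C)C)[C@@H](CO[Si](C)(C)C(C)(C)C)c1cc(C=O)cc(OC)c1OCc1ccccc1 | intermediate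
40 | {4-benzyloxy-3-[(1S,2R)-1-(4-benzyloxy-3-methoxyphenyl)-1,3-bis(tert-butyldimethylsilyloxy)propan-2-yl]-5-methoxyphenyl}methanol | COc1cc(ccc1OCc1ccccc1)[C@@H](O[Si](C)(C)C(C)(C)C)[C@@H](CO[Si](C)(C)C(C)(C)C)c1cc(CO)cc(OC)c1OCc1ccccc1 | intermediate
41 | ring C arm benzylic bromide (CH2Br in place of CH2OH of 40) | COc1cc(ccc1OCc1ccccc1)[C@@H](O[Si](C)(C)C(C)(C)C)[C@@H](CO[Si](C)(C)C(C)(C)C)c1cc(CBr)cc(OC)c1OCc1ccccc1 | intermediate
42 | (S)-epichlorohydrin | ClC[C@@H]1CO1 | starting material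
43 | diethyl malonate | CCOC(=O)CC(=O)OCC | starting material
44 | ethyl (1R,5S)-2-oxo-3-oxabicyclo[3.1.0]hexane-1-carboxylate | O=C1OC[C@H]2C[C@@]12C(=O)OCC | intermediate
45 | aryllithium from 21 (Li in place of Br) | COc1cc(ccc1OCc1ccccc1)[C@@H](O[Si](C)(C)C(C)(C)C)[C@H](CO[Si](C)(C)C(C)(C)C)c1cc([Li])cc(OC)c1OCc1ccccc1 | intermediate
46 | arylmagnesium bromide from 21 | COc1cc(ccc1OCc1ccccc1)[C@@H](O[Si](C)(C)C(C)(C)C)[C@H](CO[Si](C)(C)C(C)(C)C)c1cc([Mg]Br)cc(OC)c1OCc1ccccc1 | intermediate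
47 | ethyl (3R,4S)-4-(arylmethyl)-2-oxotetrahydrofuran-3-carboxylate, aryl = ring B arm | COc1cc(ccc1OCc1ccccc1)[C@@H](O[Si](C)(C)C(C)(C)C)[C@H](CO[Si](C)(C)C(C)(C)C)c1cc(C[C@@H]2COC(=O)[C@H]2C(=O)OCC)cc(OC)c1OCc1ccccc1 | intermediate
48 | (3R,4S)-4-(arylmethyl)-2-oxotetrahydrofuran-3-carboxylic acid, aryl = ring B arm | COc1cc(ccc1OCc1ccccc1)[C@@H](O[Si](C)(C)C(C)(C)C)[C@H](CO[Si](C)(C)C(C)(C)C)c1cc(C[C@@H]2COC(=O)[C@H]2C(O)=O)cc(OC)c1OCc1ccccc1 | intermediate
49 | (4S)-4-(arylmethyl)dihydrofuran-2(3H)-one, aryl = ring B arm | COc1cc(ccc1OCc1ccccc1)[C@@H](O[Si](C)(C)C(C)(C)C)[C@H](CO[Si](C)(C)C(C)(C)C)c1cc(C[C@@H]2COC(=O)C2)cc(OC)c1OCc1ccccc1 | intermediate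
50 | lithium enolate of 49 | [Li+].COc1cc(ccc1OCc1ccccc1)[C@@H](O[Si](C)(C)C(C)(C)C)[C@H](CO[Si](C)(C)C(C)(C)C)c1cc(C[C@@H]2COC([O-])=C2)cc(OC)c1OCc1ccccc1 | intermediate
51 | tetra-O-benzyl tetra-O-TBS derivative of the target, (3S,4S)-lactone | COc1cc(ccc1OCc1ccccc1)[C@@H](O[Si](C)(C)C(C)(C)C)[C@H](CO[Si](C)(C)C(C)(C)C)c1cc(C[C@@H]2COC(=O)[C@H]2Cc2cc(OC)c(OCc3ccccc3)c(c2)[C@H](CO[Si](C)(C)C(C)(C)C)[C@H](O[Si](C)(C)C(C)(C)C)c2ccc(OCc3ccccc3)c(OC)c2)cc(OC)c1OCc1ccccc1 | intermediate
52 | tetra-O-benzyl ether of the target | COc1cc(ccc1OCc1ccccc1)[C@@H](O)[C@H](CO)c1cc(C[C@@H]2COC(=O)[C@H]2Cc2cc(OC)c(OCc3ccccc3)c(c2)[C@H](CO)[C@H](O)c2ccc(OCc3ccccc3)c(OC)c2)cc(OC)c1OCc1ccccc1 | intermediate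
53 | CNP0113972.1 | COc1cc([C@@H](O)[C@H](CO)c2cc(C[C@@H]3COC(=O)[C@H]3Cc3cc(OC)c(O)c([C@H](CO)[C@H](O)c4ccc(O)c(OC)c4)c3)cc(OC)c2O)ccc1O | target

**Step count**

Total: 31 steps. Longest linear sequence: 20 steps (1–4, 6, 14–25, 29–31).

**Steps most likely to fail**

1. Step 11 (proposed method, ring B arm). Cation 16 may lose the C8 proton to give a stilbene faster than the carbonate oxygen adds, or the closure may show poor facial selectivity at C7. The fallback builds the C7–O bond together with the C7–C8 bond by an Evans aldol reaction; it sets out from imide 23 and comes back at 20. Imide 23 is converted to its boron Z-enolate (n-Bu2BOTf, i-Pr2NEt, CH2Cl2, 0 °C) and combined at −78 °C with commercial 4-benzyloxy-3-methoxybenzaldehyde. The syn aldol should give (4R)-4-benzyl-3-[(2R,3R)-3-(4-benzyloxy-3-methoxyphenyl)-2-(5-bromo-3-methoxy-2-triisopropylsilyloxyphenyl)-3-hydroxypropanoyl]oxazolidin-2-one F1, which has C8 as in 20 but C7 epimeric. LiBH4 should then give the (1R,2S)-1,3-diol F2, and t-BuMe2SiCl/imidazole its primary silyl ether F3. Mitsunobu reaction with 4-nitrobenzoic acid should give the C7-inverted (1S,2S)-4-nitrobenzoate F4. Bu4NF followed by K2CO3 in MeOH removes both silyl groups and the ester to give triol 19, which is benzylated as in the second stage of step 12 to give 20.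

2. Step 18 (proposed method, ring C arm). The same elimination from cation 29 or weak facial control may occur. The fallback sets out from imide 10 and comes back at 37, making steps 19–23 unnecessary. The boron enolate of 10 (n-Bu2BOTf, i-Pr2NEt) and 4-benzyloxy-3-methoxybenzaldehyde should give the syn aldol adduct (4S)-4-benzyl-3-[(2S,3S)-3-(4-benzyloxy-3-methoxyphenyl)-2-(5-bromo-3-methoxy-2-triisopropylsilyloxyphenyl)-3-hydroxypropanoyl]oxazolidin-2-one F5, which already has both arm centres as needed. LiBH4 should give the (1S,2R)-1,3-diol F6, and Bu4NF the (1S,2R)-phenol triol F7. BnBr/K2CO3 in DMF should give the (1S,2R)-1-(4-benzyloxy-3-methoxyphenyl)-2-(2-benzyloxy-5-bromo-3-methoxyphenyl)propane-1,3-diol F8. t-BuMe2SiOTf (2.5 equiv) with 2,6-lutidine then gives 37.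

3. Step 21 (Mitsunobu inversion). The oxyphosphonium ion at the electron-rich benzylic C7′ may ionise, leading to partial retention or elimination. The fallback replaces substitution by oxidation and reduction; it sets out from 34 and comes back at 36. Dess–Martin periodinane (NaHCO3, CH2Cl2) should give (2R)-1-(4-benzyloxy-3-methoxyphenyl)-2-(2-benzyloxy-5-bromo-3-methoxyphenyl)-3-(tert-butyldimethylsilyloxy)propan-1-one F9. LiBH(s-Bu)3 in THF at −78 °C should then add hydride anti to ring C on C8′ (Felkin–Anh control), which corresponds to the 7′S alcohol 36.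

**Further compounds**

F1 | step 11 | (4R)-4-benzyl-3-[(2R,3R)-3-(4-benzyloxy-3-methoxyphenyl)-2-(5-bromo-3-methoxy-2-triisopropylsilyloxyphenyl)-3-hydroxypropanoyl]oxazolidin-2-one | COc1cc(ccc1OCc1ccccc1)[C@H](O)[C@H](C(=O)N1[C@H](Cc2ccccc2)COC1=O)c1cc(Br)cc(OC)c1O[Si](C(C)C)(C(C)C)C(C)C
F2 | step 11 | (1R,2S)-1-(4-benzyloxy-3-methoxyphenyl)-2-[5-bromo-3-methoxy-2-(triisopropylsilyloxy)phenyl]propane-1,3-diol | COc1cc(ccc1OCc1ccccc1)[C@H](O)[C@H](CO)c1cc(Br)cc(OC)c1O[Si](C(C)C)(C(C)C)C(C)C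
F3 | step 11 | (1R,2S)-1-(4-benzyloxy-3-methoxyphenyl)-2-[5-bromo-3-methoxy-2-(triisopropylsilyloxy)phenyl]-3-(tert-butyldimethylsilyloxy)propan-1-ol | COc1cc(ccc1OCc1ccccc1)[C@H](O)[C@H](CO[Si](C)(C)C(C)(C)C)c1cc(Br)cc(OC)c1O[Si](C(C)C)(C(C)C)C(C)C
F4 | step 11 | (1S,2S)-1-(4-benzyloxy-3-methoxyphenyl)-2-[5-bromo-3-methoxy-2-(triisopropylsilyloxy)phenyl]-3-(tert-butyldimethylsilyloxy)propyl 4-nitrobenzoate | COc1cc(ccc1OCc1ccccc1)[C@@H](OC(=O)c1ccc(cc1)[N+](=O)[O-])[C@H](CO[Si](C)(C)C(C)(C)C)c1cc(Br)cc(OC)c1O[Si](C(C)C)(C(C)C)C(C)C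
F5 | step 18 | (4S)-4-benzyl-3-[(2S,3S)-3-(4-benzyloxy-3-methoxyphenyl)-2-(5-bromo-3-methoxy-2-triisopropylsilyloxyphenyl)-3-hydroxypropanoyl]oxazolidin-2-one | COc1cc(ccc1OCc1ccccc1)[C@@H](O)[C@@H](C(=O)N1[C@@H](Cc2ccccc2)COC1=O)c1cc(Br)cc(OC)c1O[Si](C(C)C)(C(C)C)C(C)C
F6 | step 18 | (1S,2R)-1-(4-benzyloxy-3-methoxyphenyl)-2-[5-bromo-3-methoxy-2-(triisopropylsilyloxy)phenyl]propane-1,3-diol | COc1cc(ccc1OCc1ccccc1)[C@@H](O)[C@@H](CO)c1cc(Br)cc(OC)c1O[Si](C(C)C)(C(C)C)C(C)C
F7 | step 18 | (1S,2R)-1-(4-benzyloxy-3-methoxyphenyl)-2-(5-bromo-2-hydroxy-3-methoxyphenyl)propane-1,3-diol | COc1cc(ccc1OCc1ccccc1)[C@@H](O)[C@@H](CO)c1cc(Br)cc(OC)c1O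
F8 | step 18 | (1S,2R)-1-(4-benzyloxy-3-methoxyphenyl)-2-(2-benzyloxy-5-bromo-3-methoxyphenyl)propane-1,3-diol | COc1cc(ccc1OCc1ccccc1)[C@@H](O)[C@@H](CO)c1cc(Br)cc(OC)c1OCc1ccccc1
F9 | step 21 | (2R)-1-(4-benzyloxy-3-methoxyphenyl)-2-(2-benzyloxy-5-bromo-3-methoxyphenyl)-3-(tert-butyldimethylsilyloxy)propan-1-one | COc1cc(ccc1OCc1ccccc1)C(=O)[C@@H](CO[Si](C)(C)C(C)(C)C)c1cc(Br)cc(OC)c1OCc1ccccc1
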